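## Structural features

Target 29 is a labdane-type diterpenoid ester on a cis-fused decalin. Ring A (C1–C5, C10) and ring B (C5–C10) share the C5–C10 bond; C10 carries the angular methyl C20, C9 the chain C11–C16, C8 a tertiary hydroxyl and the methyl C17, and C4 the methyl C18 and the oxymethylene C19, which is acylated by (Z)-4-hydroxycinnamic acid. With the face of C20 called β, H-5, C11 and C17 are also β, the C8 hydroxyl is α, ring A leaves ring B through C1 and C4 on the α face, and on C4 the methyl is cis to H-5 while C19 is cis to C6. The five stereocentres C4, C5, C10, C9 and C8 are contiguous (4R,5S,8R,9R,10S); two are quaternary carbons and one is a tertiary carbinol. The chain ends in a 2-substituted buta-1,3-diene (C13=C16, C14=C15) that does not tolerate hydrogenation, radicals, strong acid or long heating. The Z-enoate isomerises under light, base or nucleophilic catalysts, the phenol must be masked during olefination, and every carbonyl placed β to the C8 oxygen or β to a cyclobutanol oxygen is a retro-aldol or β-elimination hazard. The real difficulty is the core: a cis ring fusion whose angular methyl sits on a quaternary carbon between three further stereocentres, plus a second quaternary centre at C4 in a fixed relation to it. The key step delivers C1–C4 of ring A as a cyclobutene: the ring B enone (C6=O, C5=C10) takes it up on one face, forming C1–C10 and C4–C5 with C5 and C10 cis, and the C1–C4 bond of the resulting bicyclo[2.2.0]hexane-1,4-diol is cut later to open ring A as a 1,4-dione. The configurations of C8 and C9 in enone 7 and of C5, C8, C9 and C10 in adduct 9 were checked centre by centre against 29 and agree; the one design change is that the C8 and C11 oxygens are tied into one ring, because an axial C17 is not guaranteed with two independent silyl ethers.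

## Logic of the disconnections

29 ⇒ 28 ⇒ 26 + 27. Cut: the aryl O–Si bond, then the enoate Cα=Cβ bond. The Z double bond is the most fragile element and is made last, under kinetic control, on the finished alcohol part. The aromatic half becomes a purchasable aldehyde. Demand: a Z-selective olefination and a desilylation that tolerate the free tertiary hydroxyl and the diene and do not isomerise the enoate.

26 ⇒ 25 ⇒ 24. Cut: the C–P bond, then the C19 O–acyl bond. The olefination handle is placed on the only primary hydroxyl. Demand: acylation at C19–OH and not at the tertiary C8–OH.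

24 ⇒ 21 + 22 (through 23). Cut: C12–C13. The diene enters in one piece after all reductions and strong-base steps, and the chain shrinks to a vinyl group. Demand: boron on C12 only, and a cross-coupling with an alkenyl chloride that beats β-hydride elimination in the presence of two free hydroxyls.

21 ⇒ 20 ⇒ 19 ⇒ 18. Cut: C4–C18; C19 is traced back from alcohol to aldehyde to enol ether. The quaternary centre is built by alkylating a C4 carbaldehyde enolate. Demand: the electrophile must arrive cis to H-5, and the C8 alkoxide must not be alkylated.

18 ⇒ 16 (through 17) ⇒ 15. The C1 carbonyl is added back and the C4=C19 bond is cut. Both ring A carbonyls arise together; one is used and one removed. Demand: olefination at C4 only, no epimerisation at C5, and a C1 reduction that spares enol ether and vinyl group.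

15 ⇒ 14. The C1–C4 bond is reconnected (it is cut in the forward direction). Ring A collapses to a cyclobutane-1,2-diol that carries C5 and C10 rigidly. Demand: a neutral cleavage.

14 ⇒ 13 ⇒ 12. Cut: C11=C12; the aldehyde is traced back to the primary alcohol. C12 is added while ring A is still masked as the diol, so no ring A ketone competes and no second primary alcohol exists. Demand: oxidation of one primary hydroxyl among three tertiary ones, and a methylenation without base.

12 ⇒ 11 ⇒ 10 ⇒ 9. The Si–O bonds are restored and the C6 carbonyl is added back through the enol triflate. The carbonyl that the photochemistry needs must be gone before the cyclobutanols are unmasked, or retro-aldol cleaves C4–C5. Demand: deoxygenation with no radical or cation at C6 and no loss of silyl groups.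

9 ⇒ 7 + 8. Cut: C1–C10 and C4–C5. A tricycle with four new stereocentres becomes a monocyclic enone with two stereocentres and a symmetrical purchasable alkene. Demand: attack on the α face of the enone.

7 ⇒ 6 ⇒ 5. The C6 oxygen is removed, then C5=C10 is cut. Demand: oxidation at the ring methylene and not at C9–H or C20; ring closure between two hindered alkenes.

5 ⇒ 4 ⇒ 2 + 3 ⇒ 1. The Si–O bonds are cut, then C9–C10, then the epoxide is traced to the allylic alcohol. One catalytic asymmetric epoxidation supplies both stereocentres of the precursor. Demand: the (2R,3R)-epoxide and attack at the secondary epoxide carbon with inversion.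

## Other disconnections considered

Alternative 1: The cut is C4–C5. The dienone A2, with a 4-cyanopentyl chain on quaternary C10, is deprotonated at C4 with KN(SiMe3)2. The tertiary nitrile anion adds 6-exo to C5 and closes ring A to the cis-fused enone A1 (C7=O, C8=C9).
- In favour: one ionic step gives ring A with C1–C3 already methylene, the cis fusion, and the C4 quaternary centre with C19 at the nitrile oxidation level. No photochemistry is needed and no C1 or C6 oxygen has to be removed. On ring A economy this is better than the chosen plan, which spends steps 7, 8 and 13–17 there.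
- Against: (a) C10 of A2 is a stereocentre whose two vinyl arms differ only by a remote methyl, so an enantioselective route to A2 is a hard problem in itself, whereas the chosen plan takes its absolute configuration from one epoxidation. (b) The C4 configuration depends on the face of a nearly linear metalated nitrile; here the alternative is only the equal of the chosen plan, whose step 16 is also substrate-controlled. (c) After A1 the side chain must be added at C9 next to quaternary C10, the C8 carbinol created with the right configuration and C7=O removed; the chosen plan settles C8 and C9 before its key step.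
- Mechanism: a reversible Michael closure under thermodynamic control, against an irreversible photocycloaddition.
- Step economy: about equal overall, with the risk moved from ring A to ring B.

Alternative 2: The cuts are C5–C10 and C3–C4. The triene A4 (Z-tethered diene C3=C2–C1=C10, (Z)-2-methyl enoate C4=C5) cyclises with Me2AlCl or heat to the octalin A3.
- In favour: both rings and C4, C5 and C10 form in one step. The C4 configuration is passed on stereospecifically from the enoate geometry, which is better than the enolate alkylation of the chosen plan. C19 arrives as an ester and ring A needs only hydrogenation of C1=C2, the best economy after the key step of all four plans.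
- Against: the transition state joins a fully substituted diene terminus (C10) to a trisubstituted enoate carbon (C4) and makes two quaternary centres at once. A Z-tethered diene reaches the s-cis conformer poorly and can undergo a 1,5-hydrogen shift from C9–H instead. Nothing comparable to a ring lock controls the diene face relative to C8 and C9. A4 needs a stereodefined trisubstituted Z-diene and a Z-enoate, which may cost the steps saved later.
- Equal points: both plans obtain the cis fusion by mechanistic necessity, and both can draw C8 and C9 from the same epoxide chemistry.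

Alternative 3: The cuts are C5–C6 and C9–C10. The alkylzinc reagent A7 adds to C5 of the enone ketal A6 under Cu(OTf)2 and a chiral phosphoramidite, and the C10 zinc enolate closes ring B on the (E)-enoate to give A5.
- In favour: the plan is convergent, so its longest linear sequence is shorter (better). C6 arrives as a methylene, so no deoxygenation is needed there (better). C9 receives a two-carbon ester arm, so C12 is already present (better than the one-carbon handle that costs steps 10 and 11 here).
- Against: the conjugate addition must occur at C5 between the ketal carbon and the methyl-bearing C10. A7 carries a tertiary silyloxy centre and an enoate and would be used as a diorganozinc or mixed reagent, which wastes or mis-transfers a valuable group. Catalyst control at C5 must match the resident C8 centre. The Michael closure sets C9 and C10 together, and nothing obvious enforces C20 cis to C11.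
- Equal points: ring A still carries the C1 ketone and a C4 carbonyl equivalent, so the C4 homologation and C1 deoxygenation remain as in the chosen plan.
- Mechanism: two ionic steps, the second reversible, against one irreversible photochemical step whose facial course is set by a ring lock.

Key step: step 6

Assumption: faces are named with C20 as β, and 2-chlorobuta-1,3-diene (22) is taken to be purchasable as a stabilised solution.

## Route

Step 1
Reactants: 1 geraniol
Product: 2 (2R,3R)-2,3-epoxygeraniol
Conditions: Ti(OiPr)4 (5 mol %), D-(−)-diethyl tartrate (6 mol %), t-BuOOH, 4 Å MS, CH2Cl2, −20 °C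
Reagents that add atoms: tert-butyl hydroperoxide, CC(C)(C)OO
Why: Sharpless asymmetric epoxidation of an allylic alcohol; the titanium–D-tartrate complex delivers oxygen to the face that gives the (2R,3R)-epoxide, which fixes C8 directly and C9 after the inversion in step 2.

Step 2
Reactants: 2 (2R,3R)-2,3-epoxygeraniol; 3 isopropenylmagnesium bromide
Product: 4 (2S,3R)-3,7-dimethyl-2-(prop-1-en-2-yl)oct-6-ene-1,3-diol
Conditions: 3 (3 equiv), CuI (10 mol %), THF, −30 → 0 °C
Reagents that add atoms: none
Why: Copper-catalysed Grignard opening of a 2,3-epoxy alcohol by SN2 attack at the secondary epoxide carbon (future C9) with inversion, while the tertiary C–O bond (future C8) stays intact, so the 1,3-diol results; one equivalent of 3 is consumed by the free hydroxyl.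

Step 3
Reactants: 4 (2S,3R)-diol
Product: 5 (4R,5S)-2,2-di-tert-butyl-4-methyl-4-(4-methylpent-3-en-1-yl)-5-(prop-1-en-2-yl)-1,3,2-dioxasilinane
Conditions: t-Bu2Si(OTf)2, 2,6-lutidine, CH2Cl2, 0 °C → rt
Reagents that add atoms: di-tert-butylsilyl bis(trifluoromethanesulfonate), CC(C)(C)[Si](OS(=O)(=O)C(F)(F)F)(OS(=O)(=O)C(F)(F)F)C(C)(C)C
Why: Bis-silylation of a 1,3-diol to a six-membered silylene, the ditriflate being reactive enough for the tertiary hydroxyl; this ring is the conformational lock that later holds C17 axial and the C8–O bond equatorial.

Step 4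
Reactants: 5 silylene diene
Product: 6 (4aS,8aR)-2,2-di-tert-butyl-5,8a-dimethyl-4a,7,8,8a-tetrahydro-4H-benzo[d][1,3,2]dioxasiline
Conditions: second-generation Grubbs catalyst (5 mol %), toluene, 80 °C
Reagents that add atoms: none
Why: Ring-closing metathesis in which the gem-dimethyl alkene is the leaving terminus (isobutene) and the isopropenyl group becomes the ring alkene C5=C10; the silylene holds both alkenyl arms equatorial and gauche, which favours the trans-fused six-membered ring, and no stereocentre is touched.

Step 5
Reactants: 6 ring B cyclohexene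
Product: 7 (4aS,8aR)-2,2-di-tert-butyl-5,8a-dimethyl-4a,8-dihydro-4H-benzo[d][1,3,2]dioxasilin-7(8aH)-one (ring B enone, C6=O, C5=C10)
Conditions: Rh2(cap)4 (dirhodium tetrakis(caprolactamate), 1 mol %), t-BuOOH (70% aq), K2CO3, CH2Cl2, rt
Reagents that add atoms: tert-butyl hydroperoxide, CC(C)(C)OO
Why: Dirhodium-catalysed allylic oxidation with tert-butyl hydroperoxide (hydrogen abstraction by tert-butylperoxyl radical, mixed peroxide, ketone); the secondary ring methylene C6 next to the CH end of the alkene should react in preference to the shielded tertiary C9–H and the methyl C20.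

Step 6
Reactants: 7 silylene-locked ring B enone; 8 1,2-bis(trimethylsilyloxy)cyclobutene
Product: 9 cis-anti-cis photoadduct (C6 ketone; cyclobutane C1–C4–C5–C10 on the α face of ring B; 5β-H; 10β-CH3; OTMS on C1 and C4; outer cyclobutane C1–C2–C3–C4 anti to ring B)
Conditions: 8 (5 equiv), hν (λ ≥ 300 nm, Pyrex), hexane, −20 °C
Reagents that add atoms: none
Why: Excitation and intersystem crossing give the triplet enone, which bonds to the electron-rich alkene 8 to form a triplet 1,4-diradical that closes after spin inversion; the closest known reaction type is the enone–alkene [2+2] photocycloaddition with 1,2-bis(silyloxy)cycloalkenes used as a Diels–Alder equivalent. The one ring closed is the cyclobutane C1–C4–C5–C10, by stepwise collapse of the diradical (bonds C1–C10 and C4–C5) and not by a concerted addition. C10 is set by the face of attack: the trans-fused dioxasilinane fixes ring B with C17 axial on the β face, 1,3 to C10, and only the axial H-9 on the α face, so C1 should enter α and C20 end up β, cis to C11. C5 is set by the ring closure, which must be cis on the cyclohexanone; any trans-fused adduct is strained and can epimerise α to C6=O to the cis isomer. C1 and C4 are necessarily cis at the four–four fusion and should lie anti to ring B for steric reasons; both are erased at the glycol cleavage. The step therefore needs facial selectivity only, since 8 is symmetrical and has no regiochemistry, and the ring lock secures it. A β-methyl enone too hindered for a thermal cycloaddition reacts here because the excited state is the reactive partner.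

Step 7
Reactants: 9 photoadduct
Product: 10 C6 enol triflate (C6=C7) of 9
Conditions: KN(SiMe3)2, PhNTf2, THF, −78 °C
Reagents that add atoms: N-phenylbis(trifluoromethanesulfonimide), FC(F)(F)S(=O)(=O)N(c1ccccc1)S(=O)(=O)C(F)(F)F
Why: Kinetic enolisation and O-sulfonylation (enol triflate formation): the bulky amide removes a C7 proton and not the C5 methine, a cyclobutane carbon between two quaternary centres; the equatorial C8–O bond lies in the enolate plane, so β-elimination is stereoelectronically disfavoured, and the intact silyl ethers exclude retro-aldol cleavage of C4–C5.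

Step 8
Reactants: 10 enol triflate
Product: 11 C6-methylene compound (bis-TMS ether, silylene)
Conditions: H2 (1 atm), PtO2, 2,6-lutidine, EtOAc, rt
Reagents that add atoms: none
Why: Catalytic hydrogenolysis of an enol triflate over platinum (C–O cleavage and saturation) replaces the former carbonyl by a methylene without a radical or cation at C6 that could open the adjacent cyclobutane; 2,6-lutidine takes up the triflic acid so the silyl ethers survive.

Step 9
Reactants: 11 C6-methylene compound
Product: 12 tetraol (C1-OH, C4-OH, C8-OH tertiary; C11-OH primary)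
Conditions: HF·pyridine, pyridine, THF, 0 °C → rt
Reagents that add atoms: none
Why: Fluoride-driven cleavage of all Si–O bonds (Si–F formation); with C6 now a methylene the freed cyclobutanols have no carbonyl β to them, so no retro-aldol path exists.

Step 10
Reactants: 12 tetraol
Product: 13 C11 aldehyde (β-hydroxy aldehyde with intact cyclobutane-1,2-diol)
Conditions: SO3·pyridine, DMSO, i-Pr2NEt, CH2Cl2, 0 °C
Reagents that add atoms: none
Why: Parikh–Doering oxidation (activated DMSO): only the single primary hydroxyl can be oxidised, the three tertiary ones are inert, and the cold, weakly basic medium spares the β-hydroxy aldehyde and its C9 stereocentre.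

Step 11
Reactants: 13 C11 aldehyde
Product: 14 C9-vinyl triol (C11=C12)
Conditions: Zn, CH2I2, Ti(OiPr)4, THF, rt
Reagents that add atoms: diiodomethane, ICI
Why: Takai methylenation with a geminal dizinc–titanium methylene reagent, which is nucleophilic but hardly basic, so the β-hydroxy aldehyde should not undergo retro-aldol cleavage, dehydration or epimerisation at C9; the free tertiary hydroxyls only consume reagent.

Step 12
Reactants: 14 vinyl triol
Product: 15 cis-fused 1,4-dione (C1=O, C4=O; 5β-H; 9β-vinyl; 8α-OH)
Conditions: NaIO4, THF/H2O (pH 7 buffer), 0 °C → rt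
Reagents that add atoms: none
Why: Periodate glycol cleavage through the cyclic periodate ester of the cis-diol, helped by release of the bicyclo[2.2.0]hexane strain, opens ring A as the 1,4-dione; the neutral medium leaves C5 (now α to C4=O) untouched, and C1 and C4 lose their stereochemistry by design.

Step 13
Reactants: 15 1,4-dione
Product: 16 C4 methoxymethylene enol ether (E/Z mixture), C1 ketone
Conditions: Ph3P(CH2OMe)Cl, KOtBu, THF, 0 °C
Reagents that add atoms: (methoxymethyl)triphenylphosphonium chloride, COC[P+](c1ccccc1)(c1ccccc1)c1ccccc1.[Cl-]
Why: Wittig methoxymethylenation; the C4 carbonyl, flanked by a methine, is much more accessible than the C1 carbonyl next to quaternary C10, and where the ylide acts as a base it should take a C3 proton and not the hindered C5 methine, so the cis fusion is kept.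

Step 14
Reactants: 16 enol ether ketone
Product: 18 C1-methylene enol ether, via C1 hydrazone 17 (not isolated)
Conditions: N2H4·H2O, KOH, diethylene glycol, 130 → 200 °C, Ar
Reagents that add atoms: none
Why: Wolff–Kishner reduction (Huang-Minlon procedure) through hydrazone 17 removes the hindered C1 carbonyl; the enol ether, the vinyl group and the tertiary alcohol are stable to hot alkali, and C10 is quaternary so nothing can epimerise.

Step 15
Reactants: 18 enol ether
Product: 19 C4 carbaldehyde (mixture of C4 epimers)
Conditions: 1 M HCl, THF, rt
Reagents that add atoms: water, O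
Why: Acid-catalysed enol ether hydrolysis (C-protonation, hemiacetal, loss of methanol) gives the aldehyde; the C4 configuration does not matter because the centre is enolised in step 16.

Step 16
Reactants: 19 C4 carbaldehyde
Product: 20 (4R)-4-methyl-4-carbaldehyde (methyl cis to H-5, formyl cis to C6)
Conditions: KOtBu, MeI, THF, −20 → 0 °C
Reagents that add atoms: iodomethane, CI
Why: α-Alkylation of the potassium enolate of an α-branched aldehyde; iodomethane should approach the exocyclic enolate on the convex face of the cis-decalin, anti to the C5–C6 bond, which puts the methyl cis to H-5 and the formyl group cis to C6 and so sets quaternary C4; the hindered tertiary alkoxide competes poorly for the electrophile.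

Step 17
Reactants: 20 quaternary aldehyde
Product: 21 C9-vinyl 8α,19-diol
Conditions: NaBH4, MeOH, 0 °C
Reagents that add atoms: none
Why: Borohydride reduction of the neopentyl aldehyde to the primary alcohol C19–OH; no stereocentre is involved.

Step 18
Reactants: 21 vinyl diol; 22 2-chlorobuta-1,3-diene (chloroprene)
Product: 24 diene diol (8α-hydroxy-13(16),14-dien-19-ol), via B-alkyl-9-BBN adduct 23 (not isolated)
Conditions: 9-BBN, THF, rt → 50 °C; then Pd(OAc)2, SPhos, K3PO4 (aq), 22, THF, 60 °C (sealed tube)
Reagents that add atoms: none
Why: Anti-Markovnikov hydroboration of the vinyl group with 9-BBN puts boron on C12 (borane 23), and a B-alkyl Suzuki–Miyaura coupling with the alkenyl chloride 22, enabled by the electron-rich biaryl phosphine, forms C12–C13 and delivers the 2-substituted diene in one piece; the two hydroxyls only consume borane.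

Step 19
Reactants: 24 diene diol
Product: 25 C19 bromoacetate
Conditions: BrCH2COBr, pyridine, CH2Cl2, −20 °C
Reagents that add atoms: bromoacetyl bromide, O=C(CBr)Br
Why: Acylation of the primary (neopentyl) hydroxyl by an acid bromide; the tertiary C8 hydroxyl does not react at low temperature.

Step 20
Reactants: 25 bromoacetate
Product: 26 C19 (diphenoxyphosphoryl)acetate
Conditions: (PhO)2P(O)H, Et3N, CH2Cl2, 0 °C → rt
Reagents that add atoms: diphenyl phosphite, O=[PH](Oc1ccccc1)Oc1ccccc1
Why: Michaelis–Becker reaction: the phosphite anion generated by triethylamine displaces the α-bromide (SN2) and forms the P–C bond, giving the diaryl phosphonoacetate needed for Z-selective olefination.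

Step 21
Reactants: 26 phosphonoacetate; 27 4-(tert-butyldimethylsilyloxy)benzaldehyde
Product: 28 C19 (Z)-4-(tert-butyldimethylsilyloxy)cinnamate
Conditions: NaH, THF, −78 → −20 °C, exclusion of light
Reagents that add atoms: none
Why: Horner–Wadsworth–Emmons olefination with a diaryl phosphonoacetate: the electron-poor aryloxy groups make elimination from the first-formed adduct faster than its equilibration, which should favour the Z-enoate under kinetic control at low temperature; one equivalent of base deprotonates only the phosphonoacetate.

Step 22
Reactants: 28 silyl-protected Z-ester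
Product: 29 target, 8α-hydroxy-5β-labda-13(16),14-dien-19-yl (Z)-4-hydroxycinnamate (4R,5S,8R,9R,10S)
Conditions: HF·pyridine, pyridine, THF, 0 °C, exclusion of light
Reagents that add atoms: none
Why: Fluoride cleavage of the aryl silyl ether under buffered, cold conditions in the dark frees the phenol without isomerising the Z-enoate or touching the diene.

## Compound list

1 | geraniol, (2E)-3,7-dimethylocta-2,6-dien-1-ol | CC(C)=CCC/C(C)=C/CO | starting material
2 | [(2R,3R)-3-methyl-3-(4-methylpent-3-en-1-yl)oxiran-2-yl]methanol | OC[C@H]1O[C@]1(C)CCC=C(C)C | intermediate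
3 | isopropenylmagnesium bromide | CC(=C)[Mg]Br | starting material
4 | (2S,3R)-3,7-dimethyl-2-(prop-1-en-2-yl)oct-6-ene-1,3-diol | OC[C@H](C(C)=C)[C@](C)(O)CCC=C(C)C | intermediate
5 | (4R,5S)-2,2-di-tert-butyl-4-methyl-4-(4-methylpent-3-en-1-yl)-5-(prop-1-en-2-yl)-1,3,2-dioxasilinane | CC(C)(C)[Si]1(C(C)(C)C)OC[C@H](C(C)=C)[C@@](C)(CCC=C(C)C)O1 | intermediate
6 | (4aS,8aR)-2,2-di-tert-butyl-5,8a-dimethyl-4a,7,8,8a-tetrahydro-4H-benzo[d][1,3,2]dioxasiline | CC(C)(C)[Si]1(C(C)(C)C)OC[C@@H]2C(C)=CCC[C@@]2(C)O1 | intermediate
7 | (4aS,8aR)-2,2-di-tert-butyl-5,8a-dimethyl-4a,8-dihydro-4H-benzo[d][1,3,2]dioxasilin-7(8aH)-one (ring B enone; key-step precursor) | CC(C)(C)[Si]1(C(C)(C)C)OC[C@@H]2C(C)=CC(=O)C[C@@]2(C)O1 | intermediate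
8 | 1,2-bis(trimethylsilyloxy)cyclobutene | C[Si](C)(C)OC1=C(O[Si](C)(C)C)CC1 | starting material
9 | cis-anti-cis photoadduct: C6 ketone, cyclobutane C1–C4–C5–C10 on the α face, 5β-H, 10β-CH3, 1,4-bis(trimethylsilyloxy), C8-O/C11-O di-tert-butylsilylene | CC(C)(C)[Si]1(C(C)(C)C)OC[C@@H]2[C@@]3(C)[C@]4(O[Si](C)(C)C)CC[C@]4(O[Si](C)(C)C)[C@H]3C(=O)C[C@@]2(C)O1 | intermediate
10 | C6 enol triflate (C6=C7) of 9 | CC(C)(C)[Si]1(C(C)(C)C)OC[C@@H]2[C@@]3(C)[C@]4(O[Si](C)(C)C)CC[C@]4(O[Si](C)(C)C)[C@H]3C(OS(=O)(=O)C(F)(F)F)=C[C@@]2(C)O1 | intermediate
11 | C6-methylene analogue of 9 | CC(C)(C)[Si]1(C(C)(C)C)OC[C@@H]2[C@@]3(C)[C@]4(O[Si](C)(C)C)CC[C@]4(O[Si](C)(C)C)[C@H]3CC[C@@]2(C)O1 | intermediate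
12 | tetraol: cis-cyclobutane-1,4-diol (C1, C4), 8α-OH, C11-OH; 5β-H, 10β-CH3 | OC[C@@H]1[C@@]2(C)[C@]3(O)CC[C@]3(O)[C@H]2CC[C@@]1(C)O | intermediate
13 | C11 aldehyde of 12 (triol) | O=C[C@@H]1[C@@]2(C)[C@]3(O)CC[C@]3(O)[C@H]2CC[C@@]1(C)O | intermediate
14 | 9β-vinyl triol (C11=C12) | C=C[C@@H]1[C@@]2(C)[C@]3(O)CC[C@]3(O)[C@H]2CC[C@@]1(C)O | intermediate
15 | cis-fused 9β-vinyl-8α-hydroxy-8β,10β-dimethyldecalin-1,4-dione (labdane numbering, 5β-H) | C=C[C@@H]1[C@@]2(C)C(=O)CCC(=O)[C@H]2CC[C@@]1(C)O | intermediate
16 | 4-(methoxymethylene) derivative of 15 (C1 ketone; E/Z mixture) | C=C[C@@H]1[C@@]2(C)C(=O)CCC(=COC)[C@H]2CC[C@@]1(C)O | intermediate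
17 | C1 hydrazone of 16 | C=C[C@@H]1[C@@]2(C)C(=NN)CCC(=COC)[C@H]2CC[C@@]1(C)O | intermediate
18 | 4-(methoxymethylene) compound with C1 methylene | C=C[C@@H]1[C@@]2(C)CCCC(=COC)[C@H]2CC[C@@]1(C)O | intermediate
19 | C4 carbaldehyde (C4 epimers), 9β-vinyl, 8α-OH, 5β-H | C=C[C@@H]1[C@@]2(C)CCCC(C=O)[C@H]2CC[C@@]1(C)O | intermediate
20 | (4R)-4-methyl-4-carbaldehyde (methyl cis to H-5, CHO cis to C6) | C=C[C@@H]1[C@@]2(C)CCC[C@@](C)(C=O)[C@H]2CC[C@@]1(C)O | intermediate
21 | 9β-vinyl 8α,19-diol | C=C[C@@H]1[C@@]2(C)CCC[C@@](C)(CO)[C@H]2CC[C@@]1(C)O | intermediate
22 | 2-chlorobuta-1,3-diene (chloroprene) | C=CC(Cl)=C | starting material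
23 | B-(C12-alkyl)-9-borabicyclo[3.3.1]nonane from 21 | C1CC2CCCC(C1)B2CC[C@@H]1[C@@]2(C)CCC[C@@](C)(CO)[C@H]2CC[C@@]1(C)O | intermediate
24 | 8α-hydroxy-5β-labda-13(16),14-dien-19-ol | C=CC(=C)CC[C@@H]1[C@@]2(C)CCC[C@@](C)(CO)[C@H]2CC[C@@]1(C)O | intermediate
25 | C19 bromoacetate of 24 | C=CC(=C)CC[C@@H]1[C@@]2(C)CCC[C@@](C)(COC(=O)CBr)[C@H]2CC[C@@]1(C)O | intermediate
26 | C19 (diphenoxyphosphoryl)acetate of 24 | C=CC(=C)CC[C@@H]1[C@@]2(C)CCC[C@@](C)(COC(=O)CP(=O)(Oc3ccccc3)Oc3ccccc3)[C@H]2CC[C@@]1(C)O | intermediate
27 | 4-(tert-butyldimethylsilyloxy)benzaldehyde | CC(C)(C)[Si](C)(C)Oc1ccc(C=O)cc1 | starting material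
28 | C19 (Z)-4-(tert-butyldimethylsilyloxy)cinnamate of 24 | C=CC(=C)CC[C@@H]1[C@@]2(C)CCC[C@@](C)(COC(=O)/C=C\c3ccc(O[Si](C)(C)C(C)(C)C)cc3)[C@H]2CC[C@@]1(C)O | intermediate
29 | (4R,5S,8R,9R,10S)-8-hydroxy-5β-labda-13(16),14-dien-19-yl (Z)-4-hydroxycinnamate | C=CC(=C)CC[C@@H]1[C@@]2(C)CCC[C@@](C)(COC(=O)/C=C\c3ccc(O)cc3)[C@H]2CC[C@@]1(C)O | target

## Step count and least certain steps

Total step count: 22. Longest linear sequence: 22 steps (1 → 29); 3, 8, 22 and 27 are purchased.

Step 6 (key step). Most likely failure: loss of facial control or low conversion, because two fully substituted carbons (C10 and C1) must be joined and the diradical can revert or close on the β face; part of the material may also close trans at C5. Fallback: change the control element from a ring lock to two independent bulky ethers, of which the C11 ether shields the β face directly. From 4, the primary hydroxyl is silylated (TBSCl, imidazole) to the mono-silyl ether F1 and the tertiary hydroxyl is capped (TESOTf, 2,6-lutidine) to give the bis-silyl diene F2. Metathesis then gives the cyclohexene F3 and allylic oxidation the conformationally free enone F4. Irradiation with 8 gives the adduct F5, which is carried through the enol triflate F6 to the C6-methylene compound F7. HF·pyridine removes all four silyl groups and the route is rejoined at 12.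

Step 8. Most likely failure: incomplete hydrogenolysis (saturation without C–O cleavage, or stalling at the alkene) and acid-induced loss of silyl groups if the liberated triflic acid is not scavenged fast enough. Fallback: from 10, transfer hydrogenolysis with Pd(OAc)2, PPh3 and tributylammonium formate gives the C6=C7 alkene F8, which diimide (potassium azodicarboxylate, acetic acid) saturates to 11.

Step 11. Most likely failure: retro-aldol opening of the C8–C9 bond or dehydration of the β-hydroxy aldehyde, or low conversion because the aldehyde is tied up as a hemiacetal or metal alkoxide with the neighbouring hydroxyls. Fallback: from 13, addition of the weakly basic organocerium reagent from (trimethylsilyl)methylmagnesium chloride and CeCl3 gives the β-hydroxysilane F9, and KH-induced syn-elimination (Peterson olefination) returns to 14.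

Step 13. Most likely failure: insufficient site selectivity between the two ketones, with base-induced epimerisation at C5 as a second risk, because the differentiation is purely kinetic and steric. Fallback: from 15, mono-ketalisation with ethane-1,2-diol under equilibrium conditions (PPTS, benzene, Dean–Stark) gives the C4 dioxolane F10. Wolff–Kishner reduction removes the now unique C1 carbonyl to give the ketal F11, aqueous acid unveils the C4 ketone F12, and methoxymethylenation of this single carbonyl returns to 18.

Step 16. Most likely failure: poor or reversed facial selectivity at C4, because the flexible cis-decalin may react through a conformer in which C20 screens the face cis to H-5; O-alkylation is a minor risk. Fallback: reverse the order in which the two C4 substituents arrive. From 19, the enolate is alkylated with benzyl chloromethyl ether, which enters on the same face as the methyl group would have, to give the benzyloxymethyl aldehyde F13. Wolff–Kishner reduction turns the formyl group into the methyl group to give the benzyl ether F14, and Li/NH3 removes the benzyl group to return to 21.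

Step 18. Most likely failure: slow oxidative addition into the alkenyl chloride, so that protodeboronation, β-hydride elimination or polymerisation of 22 take over. Fallback: from 23, iodinolysis (I2, NaOMe) gives the C12 iodide F15. Chloroprene 22 is converted with magnesium into buta-1,3-dien-2-ylmagnesium chloride F16, and Li2CuCl4-catalysed coupling of F15 with excess F16 returns to 24.

## Further compounds

F1 | step 6 | (2S,3R)-1-(tert-butyldimethylsilyloxy)-3,7-dimethyl-2-(prop-1-en-2-yl)oct-6-en-3-ol | CC(C)(C)[Si](C)(C)OC[C@H](C(C)=C)[C@](C)(O)CCC=C(C)C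
F2 | step 6 | C3 triethylsilyl ether of F1 | CC(C)(C)[Si](C)(C)OC[C@H](C(C)=C)[C@](C)(O[Si](CC)(CC)CC)CCC=C(C)C
F3 | step 6 | ring B cyclohexene bis-silyl ether | CC(C)(C)[Si](C)(C)OC[C@@H]1C(C)=CCC[C@@]1(C)O[Si](CC)(CC)CC
F4 | step 6 | (4S,5R)-4-(tert-butyldimethylsilyloxymethyl)-3,5-dimethyl-5-(triethylsilyloxy)cyclohex-2-enone | CC(C)(C)[Si](C)(C)OC[C@@H]1C(C)=CC(=O)C[C@@]1(C)O[Si](CC)(CC)CC
F5 | step 6 | cis-anti-cis photoadduct of F4 and 8 | CC(C)(C)[Si](C)(C)OC[C@@H]1[C@@]2(C)[C@]3(O[Si](C)(C)C)CC[C@]3(O[Si](C)(C)C)[C@H]2C(=O)C[C@@]1(C)O[Si](CC)(CC)CC
F6 | step 6 | C6 enol triflate of F5 | CC(C)(C)[Si](C)(C)OC[C@@H]1[C@@]2(C)[C@]3(O[Si](C)(C)C)CC[C@]3(O[Si](C)(C)C)[C@H]2C(OS(=O)(=O)C(F)(F)F)=C[C@@]1(C)O[Si](CC)(CC)CC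
F7 | step 6 | C6-methylene analogue of F5 | CC(C)(C)[Si](C)(C)OC[C@@H]1[C@@]2(C)[C@]3(O[Si](C)(C)C)CC[C@]3(O[Si](C)(C)C)[C@H]2CC[C@@]1(C)O[Si](CC)(CC)CC
F8 | step 8 | C6=C7 alkene (bis-TMS ether, silylene) | CC(C)(C)[Si]1(C(C)(C)C)OC[C@@H]2[C@@]3(C)[C@]4(O[Si](C)(C)C)CC[C@]4(O[Si](C)(C)C)[C@H]3C=C[C@@]2(C)O1
F9 | step 11 | C11 carbinol bearing CH2SiMe3 (β-hydroxysilane, C11 epimers) | C[Si](C)(C)CC(O)[C@@H]1[C@@]2(C)[C@]3(O)CC[C@]3(O)[C@H]2CC[C@@]1(C)O
F10 | step 13 | C4 ethylene ketal of 15 (C1 ketone) | C=C[C@@H]1[C@@]2(C)C(=O)CCC3(OCCO3)[C@H]2CC[C@@]1(C)O
F11 | step 13 | C4 ethylene ketal with C1 methylene | C=C[C@@H]1[C@@]2(C)CCCC3(OCCO3)[C@H]2CC[C@@]1(C)O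
F12 | step 13 | C4 ketone with C1 methylene (5β-H) | C=C[C@@H]1[C@@]2(C)CCCC(=O)[C@H]2CC[C@@]1(C)O
F13 | step 16 | 4-(benzyloxymethyl)-4-carbaldehyde (CH2OBn cis to C6, CHO cis to H-5) | C=C[C@@H]1[C@@]2(C)CCC[C@@](C=O)(COCc3ccccc3)[C@H]2CC[C@@]1(C)O
F14 | step 16 | C19 benzyl ether of 21 | C=C[C@@H]1[C@@]2(C)CCC[C@@](C)(COCc3ccccc3)[C@H]2CC[C@@]1(C)O
F15 | step 18 | C12 iodide, 8α,19-diol | ICC[C@@H]1[C@@]2(C)CCC[C@@](C)(CO)[C@H]2CC[C@@]1(C)O
F16 | step 18 | buta-1,3-dien-2-ylmagnesium chloride | C=CC(=C)[Mg]Cl
A1 | alternative 1 | cis-fused C7 enone with C4 methyl and nitrile | C1=C(C)C(=O)C[C@@H]2[C@](C)(C#N)CCC[C@]12C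
A2 | alternative 1 | 4-(4-cyanopentyl)-2,4-dimethylcyclohexa-2,5-dienone | N#CC(C)CCC[C@@]1(C)C=CC(=O)C(C)=C1
A3 | alternative 2 | cis-fused octalin C19 methyl ester with C1=C2 | c1ccccc1COC[C@@H]1[C@@]2(C)C=CC[C@@](C)(C(=O)OC)[C@H]2CC[C@@]1(C)O[Si](CC)(CC)CC
A4 | alternative 2 | triene with Z-tethered diene and (Z)-2-methyl enoate | C=C/C=C(C)\[C@@H](COCc1ccccc1)[C@](C)(O[Si](CC)(CC)CC)CC/C=C(C)\C(=O)OC
A5 | alternative 3 | cis-decalin-1-one 4-ketal with C8 silyl ether and C9 acetic ester arm | COC(=O)C[C@@H]1[C@@]2(C)C(=O)CCC3(OCCO3)[C@H]2CC[C@@]1(C)O[Si](CC)(CC)CC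
A6 | alternative 3 | 2-methylcyclohex-2-ene-1,4-dione 4-ethylene ketal | CC1=CC2(OCCO2)CCC1=O
A7 | alternative 3 | C6 alkylzinc iodide with C8 silyl ether and (E)-enoate | I[Zn]CC[C@@](C)(O[Si](CC)(CC)CC)/C=C/C(=O)OC
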